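0.104 h⁻¹, as a fraction of the charge of L, is the fastest that J can feed Q into an empty solution. The passage of J into Q carries no activation energy, so I use this delivery for maple, oak, alder and cedar alike.

| setting | maple | oak | cedar | alder |
|---|---|---|---|---|
| L | 0.050 M | 0.050 M | 0.050 M | 0.050 M |
| J | 3.3 mM (held) | 3.3 mM (held) | 3.3 mM (held) | 3.3 mM (held) |
| time | 15 h | 15 h | 15 h | 15 h |
| remark | at 50 °C until 10 h, from then on at −10 °C |  |  |  |
| temperature |  | 50 °C | −10 °C | 20 °C |

1. the flask that comes out highest in amount of L.Q, in percent of the L charged, or "all alike" when all lie within 1.5 percentage points (maple / oak / cedar / alder / all alike)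
2. L.Q at the end, in percent of the L charged, maple
3. L.Q at the end, in percent of the L charged, oak
4. L.Q at the end, in percent of the L charged, cedar
5. L.Q at the end, in percent of the L charged, alder

- percent here means L units held: one L2 or L.L.Q counts as two
- two of one species on the left: rate k times its square, two consumed each time
- at the start none of Q is dissolved
- all constants are for 20 °C and move with temperature by the activation energies

    J ⇌ Q, rate k1*(csat - [Q]) (k1 = 1.57 h⁻¹, csat = 3.3 mM)
    L + L.Q → L.L.Q (k2 = 22.7 M⁻¹ h⁻¹, Ea2 = 60.0 kJ mol⁻¹)
    Q → G (k3 = 0.172 h⁻¹, Ea3 = 99.0 kJ mol⁻¹)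
    2 L → L2 (k4 = 42.7 M⁻¹ h⁻¹, Ea4 = 49.0 kJ mol⁻¹)
    L + Q → L.Q (k5 = 852 M⁻¹ h⁻¹, Ea5 = 63.0 kJ mol⁻¹)
    L → D (k6 = 6.08 h⁻¹, Ea6 = 80.0 kJ mol⁻¹)
    (constants at 20 °C)

Capture, L + Q → L.Q, runs 210 times faster at 50 °C than at −10 °C, yet I expect oak to hold far less L.Q than cedar. One division clears this up. In oak L decays to D with 128 h⁻¹, while the charge of L takes up Q with 469 h⁻¹. In oak Q is therefore removed much faster than it refills at 1.57 h⁻¹, so capture there starts out running at the delivery, and at that stage dissolving is the rate-limiting step. Dividing delivery by decay removes time and gives 0.0809% of the charge in oak. This is the delivery share, the fraction of the charge that J can deliver at full rate during one mean life of L against decay. I leave out dimerisation, which at the start of maple uses L more slowly than decay, by a factor of 4.6.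

The mean life of L against decay at 50 °C is 0.469 min, much shorter than the 10 h before cooling, so I give maple the share of oak. Alder has 1.70%. In cedar decay is down to 0.144 h⁻¹, so the share is 71.9%, which is more than alder has. In cedar Q refills at 1.57 h⁻¹, faster than L decays, so the share stops measuring capture and my reckoning gives cedar a rank but no number.

The forecast names cedar, with 21% (17% to 25%) there, 2.6% in alder, and 0.14% in maple and 0.14% in oak. Its ground for cedar is “L survives for hours alongside nearly saturated Q”. My share for oak lies below its figure.

The simulation gives cedar as highest, with L.Q at 18.7% there, 2.62% in alder, 0.129% in oak and 0.129% in maple.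

In maple half of the turnover of L into D is done by 0.302 min, but half of the passage of J into Q takes until 5.31 h. The reading is 1.59 times the delivery share in oak and 1.54 times in alder, against 0.260 times in cedar. For the neighbour of maple charged with 0.12 M of L, the share falls to 0.0337%, and oak's multiple gives 0.0537%. That flask holds 0.0733% of L.Q at the end, which is 2.18 times its share.

All constants were drawn at random within sensible limits; the result is computed.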